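The route rests on cutting the C13–C16 bond of ring D. The tertiary carbinol C16 lies β to C12 across the bridgehead C13, so ring D is the aldol ring of a ring C ketone. In the key step copper hydride adds to C14 of a ring C 13-en-12-one that carries an acetonyl group on the quaternary C8; the C13 enolate, formed regiospecifically, closes ring D and sets C13 and C16 in one operation. The precursor 25 already holds rings A, B and C, the 19,10-lactone and the other seven stereocentres. It is built from (R)-4-silyloxycyclopentenone by a Diels–Alder reaction (ring C) and a Michael–aldol annulation (ring A).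

Key step: step 19

Remark: gibberellane numbering is used (ring A C1–C5/C10, ring B C5/C6/C8–C10, ring C C8/C9/C11–C14, ring D C8/C13–C16); β is the face of H5, H9 and the C15–C16 bridge, α the face of the lactone bridge; C1, C2, C3, C4, C5 of 1 become C6, C8, C9, C10, C5; the C7 acid is carried as a benzyl ester and O3 as a benzyloxymethyl ether so that the last step needs no base; centres that are erased later (C14 in 6 and 7, C4 in 16–19, C3 in 20) are drawn as the expected main isomer.

Step 1
Reactants: 1 (R)-4-(tert-butyldimethylsilyloxy)cyclopent-2-en-1-one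
Product: 2 (R)-4-(tert-butyldimethylsilyloxy)-2-iodocyclopent-2-en-1-one
Conditions: I2, pyridine, CH2Cl2, 0 °C → rt
Reagents that add atoms: iodine, [I][I]
Why: α-Iodination of an enone by pyridine addition, iodination of the enolate and elimination (Morita–Baylis–Hillman-type addition–elimination) should place iodine on the future C8 without touching the silyloxy-bearing centre.

Step 2
Reactants: 2 iodoenone; 3 tributyl(2-methylallyl)stannane
Product: 4 (R)-4-(tert-butyldimethylsilyloxy)-2-(2-methylallyl)cyclopent-2-en-1-one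
Conditions: Pd2(dba)3 (cat.), AsPh3, CuI, NMP, rt
Reagents that add atoms: none
Why: Stille coupling, in which zerovalent palladium inserts into the vinylic C–I bond and the symmetric methallyl group is transferred from tin, should give the 2-methallyl enone as a single constitutional isomer.

Step 3
Reactants: 4 methallyl enone; 5 (E)-1-(dimethylamino)-3-(tert-butyldimethylsilyloxy)buta-1,3-diene
Product: 6 cis-fused B/C cycloadduct (6-ketone; 10β-OTBS; 8β-methallyl; 9β-H; C12 silyl enol ether; 14α-NMe2)
Conditions: toluene, 90 °C, sealed tube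
Reagents that add atoms: none
Why: Normal-demand Diels–Alder reaction: the CH2 terminus of the aminosiloxydiene bonds to the enone β-carbon C9 and the amino-bearing terminus to C8, the diene adds suprafacially to the face opposite the C10 silyloxy group, so C8 and C9 are set with the methallyl group cis to H9 and the ring C oxygen lands on C12 (the endo-derived C14 amine centre is lost in step 4).

Step 4
Reactants: 6 cycloadduct
Product: 8 B/C enone enol triflate (C5=C6–OTf; 10β-OTBS; ring C 13-en-12-one), via enol triflate 7 (not isolated)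
Conditions: KN(SiMe3)2, PhNTf2, THF, −78 °C; then 0.1 M HCl, THF, 0 °C
Reagents that add atoms: N-phenylbis(trifluoromethanesulfonimide), O=S(=O)(N(c1ccccc1)S(=O)(=O)C(F)(F)F)C(F)(F)F
Why: Enol triflate formation followed by hydrolysis and E1cB loss of dimethylamine: the C6 ketone can enolise only toward C5 because C8 is quaternary, trapping by the triflimide already in the flask should outrun β-elimination of the C10 silyloxy group, and dilute acid then turns the silyl enol ether into the ring C 13-en-12-one.

Step 5
Reactants: 8 enone enol triflate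
Product: 9 12,12-ethylenedioxy ketal of 8
Conditions: Me3SiOCH2CH2OSiMe3, Me3SiOTf (cat.), CH2Cl2, −78 → −20 °C; pyridine quench
Reagents that add atoms: 1,2-bis(trimethylsilyloxy)ethane, C[Si](C)(C)OCCO[Si](C)(C)C
Why: Ketalisation with the bis-silyl ether under silyl triflate catalysis (Noyori conditions) should mask the enone carbonyl, and the quaternary γ-carbon C8 rules out migration of the C13–C14 double bond.

Step 6
Reactants: 9 ketal enol triflate
Product: 10 benzyl enoate (C5=C6–CO2Bn; 10β-OTBS; 12-ketal)
Conditions: Pd(OAc)2 (cat.), PPh3, CO (1 atm), BnOH, Et3N, DMF, 60 °C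
Reagents that add atoms: carbon monoxide, [C-]#[O+]; benzyl alcohol, OCc1ccccc1
Why: Palladium-catalysed alkoxycarbonylation of an enol triflate (oxidative addition to zerovalent palladium formed in the flask, CO insertion, alcoholysis) should install C7 on C6 as a benzyl ester conjugated to C5=C6.

Step 7
Reactants: 10 benzyl enoate
Product: 11 10β-allylic alcohol
Conditions: Bu4NF, AcOH, THF, 0 °C → rt
Reagents that add atoms: none
Why: Fluoride-induced desilylation (Si–O cleavage driven by the Si–F bond) should free the C10 hydroxyl, with acetic acid buffering against isomerisation of the γ-hydroxy enoate.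

Step 8
Reactants: 11 allylic alcohol
Product: 12 benzyl 10-oxo-5-ene-6-carboxylate (12-ketal; 8β-methallyl; 9β-H)
Conditions: Dess–Martin periodinane, NaHCO3, CH2Cl2, 0 °C → rt
Reagents that add atoms: none
Why: Dess–Martin oxidation of the allylic alcohol should give the 4-oxo-enoate; the auxiliary C10 centre is erased on purpose and the cis ring fusion at C9, now α to the ketone, is the stable one for a bicyclo[4.3.0] enone.

Step 9
Reactants: 12 keto enoate; 13 (3-bromopropoxy)(tert-butyl)dimethylsilane
Product: 15 10α-propanoate of the 10β-(3-silyloxypropyl) carbinol, via cerium alkoxide 14 (not isolated)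
Conditions: 13, Mg, THF; CeCl3, THF, −78 °C; then 12; then (EtCO)2O, DMAP (cat.), −78 → 0 °C
Reagents that add atoms: propionic anhydride, CCC(=O)OC(=O)CC
Why: Organocerium 1,2-addition to an enolisable, conjugated ketone followed by acylation of the alkoxide in the flask: the nucleophile should enter C10 from the convex β face, anti to the adjacent C9–C11 bond, which leaves the oxygen α as the lactone requires (C10 set here).

Step 10
Reactants: 15 propanoate
Product: 17 19,10α-lactone benzyl ester (5β-H; 6β-CO2Bn), via potassium ester enolate 16 (not isolated)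
Conditions: KN(SiMe3)2, THF, −78 °C; then t-BuOH, −78 → 0 °C
Reagents that add atoms: none
Why: Intramolecular Michael addition (5-exo-trig) of the propanoate enolate to C5 of the enoate: the tether from the α-oxygen on C10 forces the new C4–C5 bond onto the α face (H5 β), and protonation with tert-butoxide-mediated equilibration should leave the C6 ester β, trans to that bond and on the less crowded face.

Step 11
Reactants: 17 lactone silyl ether
Product: 18 primary alcohol (C3–OH)
Conditions: Bu4NF, AcOH, THF, rt
Reagents that add atoms: none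
Why: Buffered fluoride desilylation should free the primary alcohol without enolising the lactone or the ester.

Step 12
Reactants: 18 primary alcohol
Product: 19 C3 aldehyde
Conditions: Dess–Martin periodinane, NaHCO3, CH2Cl2, 0 °C
Reagents that add atoms: none
Why: Dess–Martin oxidation should stop at the aldehyde under buffered, non-enolising conditions that spare the allylic ketal.

Step 13
Reactants: 19 aldehyde
Product: 20 ring A aldol (3α-hydroxy; 4β-methyl; 19,10α-lactone)
Conditions: KOt-Bu (0.2 equiv), t-BuOH/THF, 0 °C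
Reagents that add atoms: none
Why: Intramolecular aldol addition (6-(enolexo)-exo-trig) under reversible conditions: the lactone C4–H is the most acidic ester-type C–H (C6–H is flanked by the quaternary C8), only the face of C4 that carries the C1–C3 chain can reach the aldehyde, so C4 is set by ring geometry, and the hydrogen-bonded equatorial 3α-alcohol is expected as the main epimer, to be corrected in steps 14 and 15.

Step 14
Reactants: 20 aldol
Product: 21 3-ketone
Conditions: Dess–Martin periodinane, NaHCO3, CH2Cl2, rt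
Reagents that add atoms: none
Why: Dess–Martin oxidation should converge both C3 epimers on one β-keto lactone, which cannot enolise toward the quaternary C4.

Step 15
Reactants: 21 3-ketone
Product: 22 3β-alcohol
Conditions: LiBH(s-Bu)3, THF, −78 °C; AcOH quench at −78 °C
Reagents that add atoms: none
Why: Ketone reduction by a bulky trialkylborohydride: equatorial attack on the chair of ring A should give the axial 3β-alcohol, trans to the axial C4–C19 bond, and the cold acidic quench keeps the alkoxide from retro-aldol.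

Step 16
Reactants: 22 3β-alcohol
Product: 23 3β-benzyloxymethyl ether
Conditions: BnOCH2Cl, i-Pr2NEt, Bu4NI (cat.), CH2Cl2, 40 °C
Reagents that add atoms: benzyl chloromethyl ether, ClCOCc1ccccc1
Why: O-Alkylation with an α-chloro ether under amine base (SN1-like substitution through the oxocarbenium ion) should protect the hindered alcohol without forming an alkoxide, so the β-hydroxy lactone cannot open.

Step 17
Reactants: 23 ketal
Product: 24 ring C 13-en-12-one (8β-methallyl)
Conditions: 1 M HCl, THF, 0 °C → rt
Reagents that add atoms: water, O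
Why: Acid hydrolysis of the allylic dioxolane should return the conjugated enone, while the formaldehyde acetal, benzyl ester, lactone and methallyl group are stable to dilute acid.

Step 18
Reactants: 24 methallyl enone
Product: 25 key-step precursor (8β-acetonyl 13-en-12-one)
Conditions: OsO4 (cat.), NaIO4, 2,6-lutidine, dioxane/H2O, rt
Reagents that add atoms: osmium tetroxide, O=[Os](=O)(=O)=O; sodium periodate, [Na+].[O-]I(=O)(=O)=O
Why: Lemieux–Johnson oxidation: OsO4 should dihydroxylate the electron-rich 1,1-disubstituted alkene much faster than the electron-poor, hindered enone double bond, and periodate cleaves the diol to the methyl ketone.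

Step 19
Reactants: 25 acetonyl enone
Product: 27 12-oxo ketol with ring D closed (16-hydroxy-16-methyl), via copper enolate 26 (not isolated)
Conditions: [(Ph3P)CuH]6 (0.4 equiv of hexamer), toluene, −40 → 0 °C; then sat. aq. NH4Cl
Reagents that add atoms: none
Why: [(Ph3P)CuH]6 (monovalent copper) transfers hydride to C14, the β-carbon of the only enone, and the resulting C13 copper enolate 26 adds within the molecule to the C16 carbonyl of the acetonyl arm before it is protonated. The closest known reaction is the copper-hydride reductive aldol cyclisation of enone–ketones. Ring D closes in the 5-(enolexo)-exo-trig mode and completes the bicyclo[3.2.1]octane. C13 is fixed by the tether, because the acetonyl arm on the β face of C8 can reach C13 only from that face; C16 is fixed by the closed six-membered transition state in which copper bridges the C12 enolate oxygen and the ketone oxygen, so the new hydroxyl points to C12 and the methyl to C14. The step needs 1,4- over 1,2-reduction and a single enolate regioisomer; hydride delivery to C14 can generate only the C13 enolate, never the C11 one, and the esters, lactone and acetal are inert to the reagent. Low temperature and a neutral quench should keep the β-hydroxy ketone from retro-aldol.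

Step 20
Reactants: 27 ketol
Product: 28 C12 tosylhydrazone
Conditions: TsNHNH2, AcOH (cat.), EtOH, 40 °C
Reagents that add atoms: p-toluenesulfonyl hydrazide, Cc1ccc(cc1)S(=O)(=O)NN
Why: Hydrazone condensation at the only ketone under mild acid; the ketol cannot dehydrate because that would put a double bond at the bridgehead C13.

Step 21
Reactants: 28 tosylhydrazone
Product: 29 12-deoxo compound (target as 3-O-benzyloxymethyl ether and C7 benzyl ester)
Conditions: catecholborane, CHCl3, 0 °C → rt; then NaOAc·3H2O, reflux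
Reagents that add atoms: none
Why: Catecholborane reduction of the tosylhydrazone (a mild Caglioti-type deoxygenation): hydride adds to C=N, acetate triggers loss of sulfinate and N2 from the diazene, leaving CH2 at C12 under near-neutral conditions that spare the lactone, ester, acetal and tertiary alcohol.

Step 22
Reactants: 29 protected acid
Product: 30 target acid CNP0343121.3
Conditions: H2 (1 atm), Pd(OH)2/C, EtOAc/EtOH, rt
Reagents that add atoms: none
Why: Hydrogenolysis of both benzylic C–O bonds (the benzyl ester, and the benzyloxymethyl ether, whose hemiacetal collapses to the alcohol) should free the acid and the 3β-alcohol without base, so C3 cannot epimerise by retro-aldol.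

Compound list
1 | (R)-4-(tert-butyldimethylsilyloxy)cyclopent-2-en-1-one | O=C1C=C[C@H](O[Si](C)(C)C(C)(C)C)C1 | starting material
2 | (R)-4-(tert-butyldimethylsilyloxy)-2-iodocyclopent-2-en-1-one | O=C1C(I)=C[C@H](O[Si](C)(C)C(C)(C)C)C1 | intermediate
3 | tributyl(2-methylallyl)stannane | CC(=C)C[Sn](CCCC)(CCCC)CCCC | starting material
4 | (R)-4-(tert-butyldimethylsilyloxy)-2-(2-methylallyl)cyclopent-2-en-1-one | O=C1C(CC(C)=C)=C[C@H](O[Si](C)(C)C(C)(C)C)C1 | intermediate
5 | (E)-1-(dimethylamino)-3-(tert-butyldimethylsilyloxy)buta-1,3-diene | CN(C)/C=C/C(=C)O[Si](C)(C)C(C)(C)C | starting material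
6 | cis-fused B/C cycloadduct: 6-ketone, 10β-OTBS, 9β-H, 8β-(2-methylallyl), C12 TBS enol ether (C12=C13), 14α-NMe2 | O=C1C[C@@H](O[Si](C)(C)C(C)(C)C)[C@@H]2CC(O[Si](C)(C)C(C)(C)C)=C[C@H](N(C)C)[C@]12CC(C)=C | intermediate
7 | C6 enol triflate (C5=C6) of 6 | FC(F)(F)S(=O)(=O)OC1=C[C@@H](O[Si](C)(C)C(C)(C)C)[C@@H]2CC(O[Si](C)(C)C(C)(C)C)=C[C@H](N(C)C)[C@]12CC(C)=C | intermediate
8 | B/C enone enol triflate: C5=C6–OTf, 10β-OTBS, 9β-H, 8β-(2-methylallyl), ring C 13-en-12-one | FC(F)(F)S(=O)(=O)OC1=C[C@@H](O[Si](C)(C)C(C)(C)C)[C@@H]2CC(=O)C=C[C@]12CC(C)=C | intermediate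
9 | 12,12-ethylenedioxy ketal of 8 | FC(F)(F)S(=O)(=O)OC1=C[C@@H](O[Si](C)(C)C(C)(C)C)[C@@H]2CC3(OCCO3)C=C[C@]12CC(C)=C | intermediate
10 | benzyl enoate: C5=C6–CO2Bn, 10β-OTBS, 12-ketal | O=C(OCc1ccccc1)C1=C[C@@H](O[Si](C)(C)C(C)(C)C)[C@@H]2CC3(OCCO3)C=C[C@]12CC(C)=C | intermediate
11 | 10β-allylic alcohol of 10 | O=C(OCc1ccccc1)C1=C[C@@H](O)[C@@H]2CC3(OCCO3)C=C[C@]12CC(C)=C | intermediate
12 | benzyl 10-oxo-5-ene-6-carboxylate, 12-ketal, 8β-(2-methylallyl), 9β-H | O=C(OCc1ccccc1)C1=CC(=O)[C@@H]2CC3(OCCO3)C=C[C@]12CC(C)=C | intermediate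
13 | (3-bromopropoxy)(tert-butyl)dimethylsilane | BrCCCO[Si](C)(C)C(C)(C)C | starting material
14 | dichlorocerium 10α-alkoxide with 10β-(3-silyloxypropyl) chain | O=C(OCc1ccccc1)C1=C[C@@](O[Ce](Cl)Cl)(CCCO[Si](C)(C)C(C)(C)C)[C@@H]2CC3(OCCO3)C=C[C@]12CC(C)=C | intermediate
15 | 10α-propanoate, 10β-(3-silyloxypropyl) | O=C(OCc1ccccc1)C1=C[C@@](OC(=O)CC)(CCCO[Si](C)(C)C(C)(C)C)[C@@H]2CC3(OCCO3)C=C[C@]12CC(C)=C | intermediate
16 | potassium enolate of the C7 benzyl ester after lactone closure | C[C@H]1C(=O)O[C@]2(CCCO[Si](C)(C)C(C)(C)C)[C@@H]3CC4(OCCO4)C=C[C@]3(CC(C)=C)C(=C(O[K])OCc3ccccc3)[C@H]12 | intermediate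
17 | 19,10α-lactone benzyl ester: 5β-H, 6β-CO2Bn, C4–H with methyl anti to C6, 10β-(3-silyloxypropyl) | C[C@H]1C(=O)O[C@]2(CCCO[Si](C)(C)C(C)(C)C)[C@@H]3CC4(OCCO4)C=C[C@]3(CC(C)=C)[C@@H](C(=O)OCc3ccccc3)[C@H]12 | intermediate
18 | primary alcohol (C3–OH) of 17 | C[C@H]1C(=O)O[C@]2(CCCO)[C@@H]3CC4(OCCO4)C=C[C@]3(CC(C)=C)[C@@H](C(=O)OCc3ccccc3)[C@H]12 | intermediate
19 | C3 aldehyde | C[C@H]1C(=O)O[C@]2(CCC=O)[C@@H]3CC4(OCCO4)C=C[C@]3(CC(C)=C)[C@@H](C(=O)OCc3ccccc3)[C@H]12 | intermediate
20 | ring A aldol: 3α-hydroxy, 4β-methyl, 19,10α-lactone, 12-ketal | C[C@@]12C(=O)O[C@]3(CC[C@H]1O)[C@@H]1CC4(OCCO4)C=C[C@]1(CC(C)=C)[C@@H](C(=O)OCc1ccccc1)[C@@H]32 | intermediate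
21 | 3-ketone | C[C@@]12C(=O)O[C@]3(CCC1=O)[C@@H]1CC4(OCCO4)C=C[C@]1(CC(C)=C)[C@@H](C(=O)OCc1ccccc1)[C@@H]32 | intermediate
22 | 3β-alcohol | C[C@@]12C(=O)O[C@]3(CC[C@@H]1O)[C@@H]1CC4(OCCO4)C=C[C@]1(CC(C)=C)[C@@H](C(=O)OCc1ccccc1)[C@@H]32 | intermediate
23 | 3β-benzyloxymethyl ether | C[C@@]12C(=O)O[C@]3(CC[C@@H]1OCOCc1ccccc1)[C@@H]1CC4(OCCO4)C=C[C@]1(CC(C)=C)[C@@H](C(=O)OCc1ccccc1)[C@@H]32 | intermediate
24 | ring C 13-en-12-one, 8β-(2-methylallyl) | C[C@@]12C(=O)O[C@]3(CC[C@@H]1OCOCc1ccccc1)[C@@H]1CC(=O)C=C[C@]1(CC(C)=C)[C@@H](C(=O)OCc1ccccc1)[C@@H]32 | intermediate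
25 | key-step precursor: ring C 13-en-12-one, 8β-acetonyl | C[C@@]12C(=O)O[C@]3(CC[C@@H]1OCOCc1ccccc1)[C@@H]1CC(=O)C=C[C@]1(CC(C)=O)[C@@H](C(=O)OCc1ccccc1)[C@@H]32 | intermediate
26 | C13 copper enolate (C12–O–Cu, C12=C13) | C[C@@]12C(=O)O[C@]3(CC[C@@H]1OCOCc1ccccc1)[C@@H]1CC(O[Cu])=CC[C@]1(CC(C)=O)[C@@H](C(=O)OCc1ccccc1)[C@@H]32 | intermediate
27 | key-step product: 12-oxo ketol, ring D closed, 16-OH toward C12, 16-methyl toward C14 | C[C@@]12C(=O)O[C@]3(CC[C@@H]1OCOCc1ccccc1)[C@@H]1CC(=O)[C@@H]4C[C@]1(C[C@]4(C)O)[C@@H](C(=O)OCc1ccccc1)[C@@H]32 | intermediate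
28 | C12 tosylhydrazone | C[C@@]12C(=O)O[C@]3(CC[C@@H]1OCOCc1ccccc1)[C@@H]1CC(=NNS(=O)(=O)c5ccc(C)cc5)[C@@H]4C[C@]1(C[C@]4(C)O)[C@@H](C(=O)OCc1ccccc1)[C@@H]32 | intermediate
29 | 12-deoxo compound: target as 3-O-benzyloxymethyl ether and C7 benzyl ester | C[C@@]12C(=O)O[C@]3(CC[C@@H]1OCOCc1ccccc1)[C@@H]1CC[C@@H]4C[C@]1(C[C@]4(C)O)[C@@H](C(=O)OCc1ccccc1)[C@@H]32 | intermediate
30 | target acid CNP0343121.3 (3β,16-dihydroxy-16-methyl 19,10-lactone 7-oic acid) | C[C@@]12C(=O)O[C@]3(CC[C@@H]1O)[C@@H]1CC[C@@H]4C[C@]1(C[C@]4(C)O)[C@@H](C(=O)O)[C@@H]32 | target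

Total step count: 22. Longest linear sequence: 22 steps (1 to 30); compounds 3, 5 and 13 are purchased.

Steps most likely to fail

Step 19. Hydride transfer to the neopentyl C14 may be slow, the copper enolate may be protonated before it cyclises, or the C16 face may not be controlled. The fallback separates reduction from bond formation. From 25, 1,4-hydrosilylation (Et3SiH, RhCl(PPh3)3 cat., toluene, 50 °C) should give the C12 triethylsilyl enol ether F1, again with the double bond only at C12–C13. A fluoride source (Bu4N[Ph3SiF2], THF, −78 °C) then releases the enolate for the same intramolecular aldol addition. Under these reversible conditions the aldol should settle on the hydrogen-bonded ketol, and the route is rejoined at 27.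

Step 3. The α-alkylated enone may react too slowly, so that thermal loss of the diene or β-elimination of the C10 silyloxy group takes over. The fallback makes the quaternary centre after the cycloaddition. From 2, the more reactive α-iodoenone should add (E)-1-methoxy-3-(tert-butyldimethylsilyloxy)buta-1,3-diene (toluene, 80 °C) to give the iodo cycloadduct F2. Keck radical allylation with 3 (AIBN, benzene, 80 °C) replaces iodine by the methallyl group with the cis ring fusion kept, giving the methallyl cycloadduct F3. Enol triflation as in step 4 gives the enol triflate F4, which is not isolated, and dilute acid returns to the route at 8.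

Step 13. Base may enolise C2 or C6 as well as C4, and retro-aldol may lead to oligomers or the wrong ring. The fallback generates the C4 enolate by reduction, not by deprotonation. From 17, α-bromination at the lactone carbon (LiN(i-Pr)2, THF, −78 °C; then CBr4) gives the bromo lactone F5. Buffered desilylation (Bu4NF, AcOH) gives the bromo alcohol F6 and Dess–Martin oxidation gives the bromo aldehyde F7. SmI2 (THF, −78 °C) then forms the samarium enolate at C4 only, and the intramolecular Reformatsky reaction returns to the route at 20.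

Further compounds
F1 | step 19 | C12 triethylsilyl enol ether (C12=C13) of the acetonyl ketone | C[C@@]12C(=O)O[C@]3(CC[C@@H]1OCOCc1ccccc1)[C@@H]1CC(O[Si](CC)(CC)CC)=CC[C@]1(CC(C)=O)[C@@H](C(=O)OCc1ccccc1)[C@@H]32
F2 | step 3 | iodo cycloadduct: 6-ketone, 8β-iodo, 9β-H, 10β-OTBS, C12 TBS enol ether, 14α-OMe | O=C1C[C@@H](O[Si](C)(C)C(C)(C)C)[C@@H]2CC(O[Si](C)(C)C(C)(C)C)=C[C@H](OC)[C@]12I
F3 | step 3 | methallyl cycloadduct: as F2 with 8β-(2-methylallyl) | O=C1C[C@@H](O[Si](C)(C)C(C)(C)C)[C@@H]2CC(O[Si](C)(C)C(C)(C)C)=C[C@H](OC)[C@]12CC(C)=C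
F4 | step 3 | C6 enol triflate of F3 | FC(F)(F)S(=O)(=O)OC1=C[C@@H](O[Si](C)(C)C(C)(C)C)[C@@H]2CC(O[Si](C)(C)C(C)(C)C)=C[C@H](OC)[C@]12CC(C)=C
F5 | step 13 | 4-bromo lactone (bromine on the face of the C1–C3 chain), silyl ether | C[C@]1(Br)C(=O)O[C@]2(CCCO[Si](C)(C)C(C)(C)C)[C@@H]3CC4(OCCO4)C=C[C@]3(CC(C)=C)[C@@H](C(=O)OCc3ccccc3)[C@H]12
F6 | step 13 | 4-bromo lactone primary alcohol | C[C@]1(Br)C(=O)O[C@]2(CCCO)[C@@H]3CC4(OCCO4)C=C[C@]3(CC(C)=C)[C@@H](C(=O)OCc3ccccc3)[C@H]12
F7 | step 13 | 4-bromo lactone C3 aldehyde | C[C@]1(Br)C(=O)O[C@]2(CCC=O)[C@@H]3CC4(OCCO4)C=C[C@]3(CC(C)=C)[C@@H](C(=O)OCc3ccccc3)[C@H]12
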